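**Remark on the chemistry:** the target has no stereocentre, so no SMILES string carries stereodescriptors. The two fallback compounds with a carbinol carbon (F2, F3) are racemic.

## Analysis of the target

The target is 2-hydroxy-4-{[2-hydroxy-4-methoxy-6-(2-oxopentyl)benzoyl]oxy}-6-propylbenzoic acid, a depside: two separate benzene rings joined by one aryl ester, with no ring to close. Ring A is the acyl half (C1 carbonyl, C2 hydroxyl, C4 methoxy, C6 CH2C(=O)CH2CH2CH3). Ring B is a salicylic acid (C1 carboxyl, C2 hydroxyl, C6 propyl) whose C4 carries the ester oxygen. There is no stereocentre, so the problems are regiochemical and chemoselective only. The aryl ester is an activated ester and does not survive hydroxide or other strong nucleophiles, and the ring B salicylic acid can lose CO2 in hot acid. The side-chain ketone sits two atoms from ring A, ortho to the acyl group, so its enol oxygen can close onto that carbonyl to an isocoumarin whenever the carbonyl is made electrophilic. The main difficulty is that the ring A acid is 2,6-disubstituted: its carbonyl carbon is shielded, acylation of a phenol is slow, and the slow step gives the side chain time to intervene. The strategy rests on ring B: in a precursor substituted at C1, C2 and C6, the hydrogens are at C3, C4 and C5, and only C4 has hydrogen on both sides. Sterically governed borylation therefore marks C4, and the O–C4 bond can then be made from the ring A carboxylate oxygen as nucleophile.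

## Retrosynthetic reasoning

**20 back to 19 and 18.** The last bond cut is the benzylic C–O bond of the ring A ether, so 20 comes from benzyl ether 19 by hydrogenolysis, a neutral step that spares the depside ester, the ketone and the salicylic acid. 19 comes from 18, where the ring B acid is a tert-butyl ester, the ring B phenol a methoxymethyl ether and the ketone a dioxolane; one aqueous acid treatment removes all three. Ring B carries no benzyl group because unhindered benzyl C–H bonds would compete in the later borylation. Ring A keeps a benzyl ether because it must survive a lithium amide, hot hydroxide and the ketalisation.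

**18 back to 9 and 17.** The depside is cut at the bond between the ester oxygen and C4 of ring B, not at the acyl C–O bond. This gives ring A acid 9 and ring B boronic acid 17. The forward reaction must join a carboxylate oxygen to an aryl carbon under oxidative copper conditions. The hindered carbonyl carbon of 9 is then a spectator, and 9 is never turned into an acyl electrophile.

**17 back to 16, 14 and 15.** The C4–B bond is traced to a C–H bond. Boronic acid 17 comes from pinacol ester 16, and 16 from arene 14 and diboron 15 by iridium-catalysed borylation. C3 is flanked by the methoxymethoxy group and C5 by the propyl group, so only C4 is open. This is cheaper than carrying an oxygen or halogen at C4 through the ring B synthesis.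

**14 back to 12, 11 and 10.** The propyl group is cut between its benzylic carbon and the ethyl unit. 14 comes from toluate 12 through benzyllithium 13 and an ethyl halide. 12 comes from 6-methylsalicylic acid 10 by tert-butyl ester formation (11) and methoxymethylation. The tert-butyl ester serves twice: it is too bulky to self-condense during lateral lithiation, and it falls in the final acid step.

**9 back to 8 and 7.** Acid 9 comes from methyl ester 8 by saponification, and 8 from keto ester 7 by ketalisation. The ketone is masked before the ester is cleaved, so the free acid never coexists with a free ketone.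

**7 back to 3, 4, 2 and 1.** The side chain is cut at the bond between the benzylic CH2 and the ketone carbon. 7 comes from toluate 3 (through benzyllithium 5 and tetrahedral adduct 6) and Weinreb amide 4. 3 comes from methyl orsellinate 1 by methylation of the free 4-hydroxyl (2) and benzylation of the chelated 2-hydroxyl. The ring A carbon skeleton and oxygen pattern are thus bought, and only one C–C bond is made.

## Alternatives that were turned down

**Alternative 1:** Ring B is cut at both the C6–propyl and C1–carboxyl bonds, leading back to 3,5-dimethoxybenzyne A2.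
- Forward key step: iodine–magnesium exchange on an ortho-iodoaryl sulfonate releases A2. A propyl Grignard reagent adds at the aryne carbon remote from the flanking methoxy group, and the arylmagnesium left next to that methoxy group is carboxylated to 2,4-dimethoxy-6-propylbenzoic acid A1.
- For: two adjacent bonds form in one flask from a symmetrical resorcinol derivative, with regiochemistry set by the inductive pull of the methoxy group and no precious metal. For the ring B carbon skeleton alone this is at least as good as protection plus lateral ethylation.
- Against: A1 is only a ring B building block. Both methyl ethers must be cleaved with a strong Lewis acid, the acid re-protected and the 4-hydroxyl distinguished from the 2-hydroxyl. With oxygen already at C4, the union can only be acylation of that phenol by the hindered ring A acid, which is the step where the synthesis is weakest.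
- Comparison: the chosen route leaves C4 as C–H, converts it to C–B, and so allows the reversed union. Its ring B protecting groups are removed together with the ketal.

**Alternative 2:** Ring A is cut at C1–C2 and C5–C6 and built by benzannulation on the ready-made ester.
- Forward key step: 1,3-dimethoxy-1-(trimethylsilyloxy)buta-1,3-diene A4 adds across the triple bond of benzyl 2-hydroxy-6-propyl-4-{[4-(2-propyl-1,3-dioxolan-2-yl)but-2-ynoyl]oxy}benzoate A5. Loss of methanol and of the silyl group aromatises to benzyl 2-hydroxy-4-({2-hydroxy-4-methoxy-6-[(2-propyl-1,3-dioxolan-2-yl)methyl]benzoyl}oxy)-6-propylbenzoate A3.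
- For: the ester bond is made from an unhindered alkynoic acid, so the hindered acylation disappears. Ring A arrives with a free 2-hydroxyl and the right methoxy position, and the end-game is shorter. On these points it is stronger than the chosen route.
- Against: a β-alkyl ynoate is a sluggish dienophile and needs heat. The propargylic CH2 can isomerise to the allenoate, the diene is moisture-sensitive, and the aryl ynoate is a Michael acceptor in a molecule with a free phenol. Two C–C bonds would be formed at the most advanced stage by the least predictable step.
- Comparison: the chosen route offers robust, separately purified fragments and a union in which regiochemistry cannot go wrong.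

**Alternative 3:** The ring A C6–CH2 bond is cut last.
- Forward key step: benzyl 2-(benzyloxy)-4-{[2-(benzyloxy)-6-bromo-4-methoxybenzoyl]oxy}-6-propylbenzoate A7 and 1-chloropentan-2-one A8 are coupled at a cathode with NiBr2(2,2'-bipyridine) and a sacrificial anode. The product is benzyl 2-(benzyloxy)-4-{[2-(benzyloxy)-4-methoxy-6-(2-oxopentyl)benzoyl]oxy}-6-propylbenzoate A6.
- For: the ketone is absent when the depside bond is made, and the all-benzyl protection falls in a single hydrogenolysis. The end-game is one step shorter than the chosen one.
- Against: low-valent nickel can insert into the acyl C–O bond of the aryl ester. A8 is readily reduced to an enolate at the cathode. The nickel enolate or product enolate lies next to the depside carbonyl and can lactonise with loss of ring B. The bromide is ortho to the ester. The depside bond of A7 must still be made by hindered acylation, and an electrolysis cell is needed.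
- Comparison: the chosen route installs the ketone first, on a simple toluate where a side reaction costs little, and masks it before the union.

Key step: step 11

## Route

Step 1
Reactants: 1 methyl 2,4-dihydroxy-6-methylbenzoate (methyl orsellinate)
Product: 2 methyl 2-hydroxy-4-methoxy-6-methylbenzoate
Conditions: MeI (1.1 equiv), K2CO3 (1.2 equiv), acetone, 50 °C
Reagents that add atoms: iodomethane, CI
Why: Williamson ether synthesis; the 2-hydroxyl is tied up in a hydrogen bond to the ester carbonyl, so with a small excess of MeI the free 4-hydroxyl is methylated selectively.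

Step 2
Reactants: 2 methyl 2-hydroxy-4-methoxy-6-methylbenzoate
Product: 3 methyl 2-(benzyloxy)-4-methoxy-6-methylbenzoate
Conditions: BnBr (1.3 equiv), K2CO3 (2 equiv), DMF, 60 °C
Reagents that add atoms: benzyl bromide, BrCc1ccccc1
Why: Williamson ether synthesis; the chelated phenol needs a dipolar solvent and warming but is the only nucleophile left.

Step 3
Reactants: 3 methyl 2-(benzyloxy)-4-methoxy-6-methylbenzoate; 4 N-methoxy-N-methylbutanamide
Product: 7 methyl 2-(benzyloxy)-4-methoxy-6-(2-oxopentyl)benzoate, via lateral benzyllithium 5 (not isolated), via tetrahedral lithium alkoxide 6 (not isolated)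
Conditions: LiN(iPr)2 (1.2 equiv), THF, −78 °C, 15 min; then 4 (1.5 equiv), −78 → −40 °C; sat. aq NH4Cl at −40 °C
Reagents that add atoms: none
Why: Lateral lithiation of an ortho-toluate gives the ester-stabilised benzyllithium 5, which acylates on Weinreb amide 4; the chelated adduct 6 persists until the cold quench, so the ketone never meets base and cannot add a second time. Low temperature and a short metalation time limit attack of 5 on the ester of unreacted 3.

Step 4
Reactants: 7 methyl 2-(benzyloxy)-4-methoxy-6-(2-oxopentyl)benzoate
Product: 8 methyl 2-(benzyloxy)-4-methoxy-6-[(2-propyl-1,3-dioxolan-2-yl)methyl]benzoate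
Conditions: (TMSOCH2)2 (2 equiv), TMSOTf (5 mol %), CH2Cl2, −78 → −20 °C; then pyridine, aq NaHCO3
Reagents that add atoms: 1,2-bis(trimethylsilyloxy)ethane, C[Si](C)(C)OCCO[Si](C)(C)C
Why: Noyori ketalisation is aprotic and cold, so the unhindered dialkyl ketone is ketalised before its enol can lactonise onto the neighbouring ester; formation of the strong Si–O–Si bond drives it.

Step 5
Reactants: 8 methyl 2-(benzyloxy)-4-methoxy-6-[(2-propyl-1,3-dioxolan-2-yl)methyl]benzoate
Product: 9 2-(benzyloxy)-4-methoxy-6-[(2-propyl-1,3-dioxolan-2-yl)methyl]benzoic acid
Conditions: KOH (10 equiv), DMSO/H2O (4:1), 90 °C; then 0 °C, 1 M HCl to pH 4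
Reagents that add atoms: potassium hydroxide, [K+].[OH-]
Why: Saponification of a 2,6-disubstituted benzoate needs poorly solvated hydroxide and heat; benzyl ether, methyl ether and dioxolane are inert to base, and acidification only to pH 4 in the cold spares the ketal. The acid should be used in step 11 without storage.

Step 6
Reactants: 10 2-hydroxy-6-methylbenzoic acid
Product: 11 tert-butyl 2-hydroxy-6-methylbenzoate
Conditions: Me2NCH(OtBu)2 (4 equiv), toluene, 80 °C
Reagents that add atoms: N,N-dimethylformamide di-tert-butyl acetal, CN(C)C(OC(C)(C)C)OC(C)(C)C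
Why: O-alkylative esterification: the amide acetal transfers tert-butyl to the carboxylate oxygen, so the hindered carbonyl carbon is not attacked; the much less acidic phenol stays free.

Step 7
Reactants: 11 tert-butyl 2-hydroxy-6-methylbenzoate
Product: 12 tert-butyl 2-(methoxymethoxy)-6-methylbenzoate
Conditions: NaH (1.3 equiv), MOMCl (1.5 equiv), THF/DMF, 0 °C → rt
Reagents that add atoms: chloromethyl methyl ether, COCCl
Why: O-alkylation of the sodium phenoxide by the reactive α-chloro ether; NaH breaks the hydrogen bond to the ester, and the tert-butyl ester is inert.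

Step 8
Reactants: 12 tert-butyl 2-(methoxymethoxy)-6-methylbenzoate
Product: 14 tert-butyl 2-(methoxymethoxy)-6-propylbenzoate, via lateral benzyllithium 13 (not isolated)
Conditions: LiN(iPr)2 (1.15 equiv), THF, −78 °C; then EtI (2 equiv), −78 → −20 °C
Reagents that add atoms: iodoethane, CCI
Why: Lateral lithiation gives benzyllithium 13, an extended enolate of an ester too bulky to self-condense, and SN2 alkylation with EtI turns methyl into propyl. Only a slight excess of base is used, so the less acidic secondary benzylic position of 14 is not metalated again.

Step 9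
Reactants: 14 tert-butyl 2-(methoxymethoxy)-6-propylbenzoate; 15 bis(pinacolato)diboron
Product: 16 tert-butyl 2-(methoxymethoxy)-6-propyl-4-(4,4,5,5-tetramethyl-1,3,2-dioxaborolan-2-yl)benzoate
Conditions: 15 (1.0 equiv), [Ir(OMe)(cod)]2 (1.5 mol %), 4,4'-di-tert-butyl-2,2'-bipyridine (3 mol %), THF, 80 °C
Reagents that add atoms: none
Why: Iridium-catalysed aromatic C–H borylation through a trivalent iridium tris(boryl) complex is governed by sterics; C3 lies next to the methoxymethoxy group and C5 next to propyl, so only C4 reacts. The substrate has no benzyl group or other unhindered arene C–H to compete.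

Step 10
Reactants: 16 tert-butyl 2-(methoxymethoxy)-6-propyl-4-(4,4,5,5-tetramethyl-1,3,2-dioxaborolan-2-yl)benzoate
Product: 17 [4-(tert-butoxycarbonyl)-3-(methoxymethoxy)-5-propylphenyl]boronic acid
Conditions: NaIO4 (3 equiv), NH4OAc (3 equiv), acetone/H2O (1:1), rt
Reagents that add atoms: water, O
Why: Periodate cleaves the pinacol released in the hydrolysis equilibrium and so drives the boronic ester to the boronic acid near neutral pH, where tert-butyl ester and methoxymethyl ether are stable.

Step 11
Reactants: 9 2-(benzyloxy)-4-methoxy-6-[(2-propyl-1,3-dioxolan-2-yl)methyl]benzoic acid; 17 [4-(tert-butoxycarbonyl)-3-(methoxymethoxy)-5-propylphenyl]boronic acid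
Product: 18 tert-butyl 4-({2-(benzyloxy)-4-methoxy-6-[(2-propyl-1,3-dioxolan-2-yl)methyl]benzoyl}oxy)-2-(methoxymethoxy)-6-propylbenzoate
Conditions: Cu(OTf)2 (0.5 equiv), pyridine (3 equiv), 17 (2.0 equiv, in two portions), powdered 4 Å molecular sieves, EtOAc, dry air, 50 °C
Reagents that add atoms: none
Why: This is a Chan–Lam-type oxidative coupling of an arylboronic acid with a carboxylic acid, a known way to aryl esters. The carboxylate of 9 binds divalent copper, 17 transfers its aryl group from boron to copper, oxidation by a second divalent copper centre (regenerated by air) gives a trivalent aryl copper carboxylate, and C–O reductive elimination joins the carboxylate oxygen to C4 of ring B. The carbonyl carbon of 9, shielded by the benzyloxy group and the ketal-bearing CH2 group, is neither attacked nor made electrophilic, so steric retardation and closure of a side-chain oxygen onto an activated acyl group are both avoided. No ring closes and no stereocentre forms. The site on ring B is fixed by the boron position, which has hydrogen on both neighbours and is therefore unhindered in transmetalation. Chemoselectivity is needed against protodeboronation, oxidation of 17 to a phenol and biaryl homocoupling; molecular sieves, dry air and a twofold amount of 17 should secure it. Cu(OTf)2 is used instead of Cu(OAc)2 so that the carboxylate of 9 is the only carboxylate on copper and no aryl acetate of ring B forms, and pyridine acts as ligand and keeps the medium basic for the methoxymethyl ether, tert-butyl ester and dioxolane.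

Step 12
Reactants: 18 tert-butyl 4-({2-(benzyloxy)-4-methoxy-6-[(2-propyl-1,3-dioxolan-2-yl)methyl]benzoyl}oxy)-2-(methoxymethoxy)-6-propylbenzoate
Product: 19 4-{[2-(benzyloxy)-4-methoxy-6-(2-oxopentyl)benzoyl]oxy}-2-hydroxy-6-propylbenzoic acid
Conditions: TFA/CH2Cl2/H2O (10:10:1), 0 °C → rt
Reagents that add atoms: water, O
Why: Acidolysis unmasks acid, phenol and ketone in one operation: the tert-butyl ester loses isobutene, and the methoxymethyl ether and dioxolane hydrolyse through oxocarbenium ions. The aryl benzyl ether and the depside ester are stable to aqueous TFA at or below room temperature, and water traps the cations.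

Step 13
Reactants: 19 4-{[2-(benzyloxy)-4-methoxy-6-(2-oxopentyl)benzoyl]oxy}-2-hydroxy-6-propylbenzoic acid
Product: 20 2-hydroxy-4-{[2-hydroxy-4-methoxy-6-(2-oxopentyl)benzoyl]oxy}-6-propylbenzoic acid
Conditions: H2 (1 atm), 10% Pd/C, EtOAc, rt
Reagents that add atoms: none
Why: Hydrogenolysis of the benzyl aryl ether is neutral; the aliphatic ketone, the aryl ester and the salicylic acid are not reduced at atmospheric pressure and room temperature.

## Compound list

1 | methyl 2,4-dihydroxy-6-methylbenzoate (methyl orsellinate) | COC(=O)c1c(C)cc(O)cc1O | starting material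
2 | methyl 2-hydroxy-4-methoxy-6-methylbenzoate | COC(=O)c1c(C)cc(OC)cc1O | intermediate
3 | methyl 2-(benzyloxy)-4-methoxy-6-methylbenzoate | COC(=O)c1c(C)cc(OC)cc1OCc1ccccc1 | intermediate
4 | N-methoxy-N-methylbutanamide | CCCC(=O)N(C)OC | starting material
5 | methyl 2-(benzyloxy)-6-(lithiomethyl)-4-methoxybenzoate (lateral benzyllithium, formed in the flask) | [Li]Cc1cc(OC)cc(OCc2ccccc2)c1C(=O)OC | intermediate
6 | lithium 1-[3-(benzyloxy)-5-methoxy-2-(methoxycarbonyl)phenyl]-2-[methoxy(methyl)amino]pentan-2-olate (tetrahedral adduct, formed in the flask) | CCCC(O[Li])(Cc1cc(OC)cc(OCc2ccccc2)c1C(=O)OC)N(C)OC | intermediate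
7 | methyl 2-(benzyloxy)-4-methoxy-6-(2-oxopentyl)benzoate | CCCC(=O)Cc1cc(OC)cc(OCc2ccccc2)c1C(=O)OC | intermediate
8 | methyl 2-(benzyloxy)-4-methoxy-6-[(2-propyl-1,3-dioxolan-2-yl)methyl]benzoate | CCCC1(Cc2cc(OC)cc(OCc3ccccc3)c2C(=O)OC)OCCO1 | intermediate
9 | 2-(benzyloxy)-4-methoxy-6-[(2-propyl-1,3-dioxolan-2-yl)methyl]benzoic acid | CCCC1(Cc2cc(OC)cc(OCc3ccccc3)c2C(=O)O)OCCO1 | intermediate
10 | 2-hydroxy-6-methylbenzoic acid | Cc1cccc(O)c1C(=O)O | starting material
11 | tert-butyl 2-hydroxy-6-methylbenzoate | Cc1cccc(O)c1C(=O)OC(C)(C)C | intermediate
12 | tert-butyl 2-(methoxymethoxy)-6-methylbenzoate | Cc1cccc(OCOC)c1C(=O)OC(C)(C)C | intermediate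
13 | tert-butyl 2-(lithiomethyl)-6-(methoxymethoxy)benzoate (lateral benzyllithium, formed in the flask) | [Li]Cc1cccc(OCOC)c1C(=O)OC(C)(C)C | intermediate
14 | tert-butyl 2-(methoxymethoxy)-6-propylbenzoate | CCCc1cccc(OCOC)c1C(=O)OC(C)(C)C | intermediate
15 | bis(pinacolato)diboron | CC1(C)OB(OC1(C)C)B1OC(C)(C)C(C)(C)O1 | starting material
16 | tert-butyl 2-(methoxymethoxy)-6-propyl-4-(4,4,5,5-tetramethyl-1,3,2-dioxaborolan-2-yl)benzoate | CCCc1cc(B2OC(C)(C)C(C)(C)O2)cc(OCOC)c1C(=O)OC(C)(C)C | intermediate
17 | [4-(tert-butoxycarbonyl)-3-(methoxymethoxy)-5-propylphenyl]boronic acid | CCCc1cc(B(O)O)cc(OCOC)c1C(=O)OC(C)(C)C | intermediate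
18 | tert-butyl 4-({2-(benzyloxy)-4-methoxy-6-[(2-propyl-1,3-dioxolan-2-yl)methyl]benzoyl}oxy)-2-(methoxymethoxy)-6-propylbenzoate | CCCC1(Cc2cc(OC)cc(OCc3ccccc3)c2C(=O)Oc2cc(OCOC)c(C(=O)OC(C)(C)C)c(CCC)c2)OCCO1 | intermediate
19 | 4-{[2-(benzyloxy)-4-methoxy-6-(2-oxopentyl)benzoyl]oxy}-2-hydroxy-6-propylbenzoic acid | CCCC(=O)Cc1cc(OC)cc(OCc2ccccc2)c1C(=O)Oc1cc(O)c(C(=O)O)c(CCC)c1 | intermediate
20 | 2-hydroxy-4-{[2-hydroxy-4-methoxy-6-(2-oxopentyl)benzoyl]oxy}-6-propylbenzoic acid | CCCC(=O)Cc1cc(OC)cc(O)c1C(=O)Oc1cc(O)c(C(=O)O)c(CCC)c1 | target

## Step count and risks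

Total step count: 13. Longest linear sequence: 8 steps (steps 1–5, then 11–13; the ring B branch, steps 6–10 then 11–13, is equally long).

**Step 11 (key step).** The most likely failure is loss of 17 by protodeboronation and by oxidation to the phenol (from traces of water) faster than C–O bond formation, because the copper carboxylate of a 2,6-disubstituted benzoate is bulky and may transmetalate and eliminate slowly. Fallback, from 17 back to 18: the boronic acid is oxidised with H2O2 and aqueous NaHCO3 in THF to tert-butyl 4-hydroxy-2-(methoxymethoxy)-6-propylbenzoate F1. This phenol is acylated with 9 by Steglich esterification (N,N'-dicyclohexylcarbodiimide, 4-pyrrolidinopyridine, CH2Cl2, rt) to give 18. This is the conventional polarity. It is tolerable here because the ketone of 9 is masked, though the reaction is expected to be slow at the shielded carbonyl and rearrangement to the N-acylurea is the main loss.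

**Step 3.** Three processes compete with acylation: attack of the benzyllithium on the ester of unreacted 3, proton transfer from the α-CH2 of 4 to the benzyllithium, and collapse of the tetrahedral adduct onto the neighbouring ester on warming. Fallback, from 3 back to 7: the same lateral anion is added to butanal, and the alkoxide closes onto the ester, so the lactonisation tendency is used productively. This gives racemic 8-(benzyloxy)-6-methoxy-3-propyl-3,4-dihydro-1H-isochromen-1-one F2. Opening with KOH in aqueous THF, evaporation and O-methylation of the potassium carboxylate with MeI in DMF give racemic methyl 2-(benzyloxy)-6-(2-hydroxypentyl)-4-methoxybenzoate F3. The shielded ester of F3 relactonises only slowly, and Dess–Martin oxidation in CH2Cl2 returns 7.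

**Step 5.** Hydroxide attack at the doubly ortho-substituted ester may be too slow for full conversion. On acidification, partial ketal hydrolysis followed by lactonisation of the freed keto acid may erode the product. Fallback, from 3 back to 9, carrying the carboxyl as an allyl ester:
- 3 is saponified before any acid-sensitive group is present (KOH, aqueous DMSO, 100 °C, strongly acidic work-up allowed) to 2-(benzyloxy)-4-methoxy-6-methylbenzoic acid F4.
- The carboxylate is O-alkylated with allyl bromide (K2CO3, DMF) to prop-2-en-1-yl 2-(benzyloxy)-4-methoxy-6-methylbenzoate F5.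
- Lateral lithiation and acylation with 4 as in step 3 give prop-2-en-1-yl 2-(benzyloxy)-4-methoxy-6-(2-oxopentyl)benzoate F6.
- Ketalisation as in step 4 gives prop-2-en-1-yl 2-(benzyloxy)-4-methoxy-6-[(2-propyl-1,3-dioxolan-2-yl)methyl]benzoate F7.
- Pd(PPh3)4 with morpholine in THF at room temperature removes the allyl group through a π-allyl palladium complex, with no attack at the shielded carbonyl carbon, and returns 9.

**Step 12.** Three groups of different acid lability must fall together. The risks are capture of tert-butyl, methoxymethyl or benzyl cations by the electron-rich rings, partial acidolysis of the benzyl ether with C-benzylation, and closure of the freed ketone enol onto the depside carbonyl with loss of ring B on prolonged exposure. Fallback, from 18 back to 20, reversing the order of the last two operations: hydrogenolysis of 18 (H2, 10% Pd/C, EtOAc) gives tert-butyl 4-({2-hydroxy-4-methoxy-6-[(2-propyl-1,3-dioxolan-2-yl)methyl]benzoyl}oxy)-2-(methoxymethoxy)-6-propylbenzoate F8. The benzyl group is then gone before any acid is applied. Treatment of F8 with TFA/CH2Cl2/H2O at 0 °C gives 20 directly, which can be precipitated with water as soon as conversion is complete to keep acid contact short.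

## Further compounds

F1 | step 11 | tert-butyl 4-hydroxy-2-(methoxymethoxy)-6-propylbenzoate | CCCc1cc(O)cc(OCOC)c1C(=O)OC(C)(C)C
F2 | step 3 | 8-(benzyloxy)-6-methoxy-3-propyl-3,4-dihydro-1H-isochromen-1-one (racemic) | CCCC1Cc2cc(OC)cc(OCc3ccccc3)c2C(=O)O1
F3 | step 3 | methyl 2-(benzyloxy)-6-(2-hydroxypentyl)-4-methoxybenzoate (racemic) | CCCC(O)Cc1cc(OC)cc(OCc2ccccc2)c1C(=O)OC
F4 | step 5 | 2-(benzyloxy)-4-methoxy-6-methylbenzoic acid | Cc1cc(OC)cc(OCc2ccccc2)c1C(=O)O
F5 | step 5 | prop-2-en-1-yl 2-(benzyloxy)-4-methoxy-6-methylbenzoate | Cc1cc(OC)cc(OCc2ccccc2)c1C(=O)OCC=C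
F6 | step 5 | prop-2-en-1-yl 2-(benzyloxy)-4-methoxy-6-(2-oxopentyl)benzoate | CCCC(=O)Cc1cc(OC)cc(OCc2ccccc2)c1C(=O)OCC=C
F7 | step 5 | prop-2-en-1-yl 2-(benzyloxy)-4-methoxy-6-[(2-propyl-1,3-dioxolan-2-yl)methyl]benzoate | CCCC1(Cc2cc(OC)cc(OCc3ccccc3)c2C(=O)OCC=C)OCCO1
F8 | step 12 | tert-butyl 4-({2-hydroxy-4-methoxy-6-[(2-propyl-1,3-dioxolan-2-yl)methyl]benzoyl}oxy)-2-(methoxymethoxy)-6-propylbenzoate | CCCC1(Cc2cc(OC)cc(O)c2C(=O)Oc2cc(OCOC)c(C(=O)OC(C)(C)C)c(CCC)c2)OCCO1
A1 | alternative 1 | 2,4-dimethoxy-6-propylbenzoic acid | CCCc1cc(OC)cc(OC)c1C(=O)O
A2 | alternative 1 | 3,5-dimethoxybenzyne (1,2-didehydro-3,5-dimethoxybenzene) | COC1=CC(OC)=CC#C1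
A3 | alternative 2 | benzyl 2-hydroxy-4-({2-hydroxy-4-methoxy-6-[(2-propyl-1,3-dioxolan-2-yl)methyl]benzoyl}oxy)-6-propylbenzoate | CCCC1(Cc2cc(OC)cc(O)c2C(=O)Oc2cc(O)c(C(=O)OCc3ccccc3)c(CCC)c2)OCCO1
A4 | alternative 2 | 1,3-dimethoxy-1-(trimethylsilyloxy)buta-1,3-diene | C=C(OC)C=C(OC)O[Si](C)(C)C
A5 | alternative 2 | benzyl 2-hydroxy-6-propyl-4-{[4-(2-propyl-1,3-dioxolan-2-yl)but-2-ynoyl]oxy}benzoate | CCCC1(CC#CC(=O)Oc2cc(O)c(C(=O)OCc3ccccc3)c(CCC)c2)OCCO1
A6 | alternative 3 | benzyl 2-(benzyloxy)-4-{[2-(benzyloxy)-4-methoxy-6-(2-oxopentyl)benzoyl]oxy}-6-propylbenzoate | CCCC(=O)Cc1cc(OC)cc(OCc2ccccc2)c1C(=O)Oc1cc(OCc2ccccc2)c(C(=O)OCc2ccccc2)c(CCC)c1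
A7 | alternative 3 | benzyl 2-(benzyloxy)-4-{[2-(benzyloxy)-6-bromo-4-methoxybenzoyl]oxy}-6-propylbenzoate | COc1cc(Br)c(C(=O)Oc2cc(OCc3ccccc3)c(C(=O)OCc3ccccc3)c(CCC)c2)c(OCc2ccccc2)c1
A8 | alternative 3 | 1-chloropentan-2-one | CCCC(=O)CCl
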